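Everything rests on cutting the C3–C3a bond of the dihydrofuran ring. In the target, C3 is bonded to the benzo carbon C3a and to an exocyclic carbonyl carbon, the arrangement produced when the aryl carbon C4a of a chroman-4-one moves from C4 to C3 and C4 leaves the ring as a carboxyl carbon. One oxidative 1,2-aryl shift of an enantiopure (S)-6-bromo-4'-tosyloxyflavanone (electron-poor C2 aryl, bromine para to the ring oxygen) therefore delivers the five-membered ring, the C3–C3a bond and the C3 stereocentre as the trans 3-carboxylate. C2 then steers hydroxylation of C3 and is finally inverted by quinone-methide equilibration, placing aryl and aroyl trans.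

Key step: step 3

Remark: the target's C2 configuration (aryl trans to the C3 aroyl group, cis to the C3 hydroxyl) is assumed to be the thermodynamically preferred C2 epimer, so that equilibration through the ring-opened quinone methide converges on it.

Step 1
Reactants: 1 4-hydroxyphenylboronic acid
Product: 2 4-(tosyloxy)phenylboronic acid
Conditions: TsCl, Et3N, THF, 0 °C → rt; dilute aq. HCl work-up
Reagents that add atoms: p-toluenesulfonyl chloride, Cc1ccc(cc1)S(Cl)(=O)=O
Why: O-sulfonylation of the phenol, which is far more nucleophilic than the B–OH groups, should give the electron-poor aryl donor, any boroxine or mixed anhydride being hydrolysed on acidic work-up.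

Step 2
Reactants: 2 4-(tosyloxy)phenylboronic acid; 3 6-bromochromone (6-bromo-4H-chromen-4-one)
Product: 4 4-[(2S)-6-bromo-4-oxo-3,4-dihydro-2H-chromen-2-yl]phenyl 4-methylbenzenesulfonate ((S)-6-bromo-4'-tosyloxyflavanone)
Conditions: [RhCl(C2H4)2]2 (cat.), (1S,4S)-2,5-diphenylbicyclo[2.2.2]octa-2,5-diene (cat.), aq. KOH (0.2 equiv), toluene/H2O, 30 °C
Reagents that add atoms: none
Why: In this Hayashi–Miyaura asymmetric 1,4-addition the aryl group on diene-bound monovalent rhodium adds to C2 of the chromone from one enantioface and so sets the C2 stereocentre under catalyst control (the diene antipode named is the one expected, by analogy with additions to cyclohexenone, to give S, and the enantiomeric diene would be used should the sense prove opposite), while the aryl bromide and the tosylate are inert to monovalent rhodium at this temperature.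

Step 3
Reactants: 4 (S)-6-bromo-4'-tosyloxyflavanone
Product: 7 methyl (2S,3S)-5-bromo-2-[4-(tosyloxy)phenyl]-2,3-dihydro-1-benzofuran-3-carboxylate (aryl and ester trans), via 4-methoxy-2H-chromene enol ether 5 (not isolated), via trans-3-iodanyl ketal 6 (not isolated)
Conditions: PhI(OAc)2 (1.2 equiv), conc. H2SO4 (cat.), HC(OMe)3, rt
Reagents that add atoms: trimethyl orthoformate, COC(OC)OC
Why: In acidic trimethyl orthoformate the ketone is ketalised and equilibrates with enol ether 5; the electrophilic trivalent iodine reagent bonds to C3 from the face remote from the C2 aryl group while methanol re-forms the C4 ketal (6), after which the benzo carbon C4a migrates from C4 to C3 with loss of iodobenzene and the dimethoxycarbenium ion at C4 is demethylated to the methyl ester. The closest known reaction is the oxidative ring contraction of flavanones to trans-2-aryl-2,3-dihydrobenzofuran-3-carboxylates with thallium trinitrate or hypervalent iodine in trimethyl orthoformate, a cyclic case of the oxidative 1,2-aryl shift that turns aryl ketones into arylacetic esters. The dihydrofuran ring is closed by contraction and not by cyclisation: the C3–C3a bond forms in a suprafacial 1,2-shift through a bridged phenonium-like transition state (formally a 3-exo-tet attack of the arene ipso carbon on C3) and C4 is pushed out of the ring. The new C3 stereocentre is controlled by C2, because iodine enters anti to the aryl group and the anti-periplanar shift inverts C3, which puts the ester trans to the aryl group, the arrangement that acid-catalysed epimerisation would also favour, while C2 keeps its configuration. The selectivity required is migration of C4a in preference to migration of the C2 aryl group (isoflavone) or plain dehydrogenation (flavone); the two ketal oxygens stabilise the positive charge left on C4, the ring oxygen ortho to C4a raises its migratory aptitude, and the tosyloxy group makes the C2 aryl ring too electron-poor to migrate or to ionise the C2–O1 bond.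

Step 4
Reactants: 7 methyl (2S,3S)-5-bromo-2-[4-(tosyloxy)phenyl]-2,3-dihydro-1-benzofuran-3-carboxylate
Product: 8 (2S,3S)-5-bromo-N-methoxy-N-methyl-2-[4-(tosyloxy)phenyl]-2,3-dihydro-1-benzofuran-3-carboxamide
Conditions: MeNHOMe·HCl, i-PrMgCl, THF, −20 → 0 °C
Reagents that add atoms: N,O-dimethylhydroxylamine hydrochloride, CNOC.Cl
Why: Aminolysis of the ester by the magnesium amide of N,O-dimethylhydroxylamine (Weinreb amide formation) should proceed at low temperature without touching the tosylate or the bromide, and any epimerisation at the acidic C3 returns the trans isomer while C2 is not affected.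

Step 5
Reactants: 9 4-bromoresorcinol
Product: 10 1-bromo-2,4-bis(methoxymethoxy)benzene
Conditions: MOMCl, i-Pr2NEt, CH2Cl2, 0 °C → rt
Reagents that add atoms: chloromethyl methyl ether, COCCl
Why: Double O-alkylation of the two phenols gives base-stable acetal (MOM) ethers that also stabilise the derived ortho-metallated species by chelation.

Step 6
Reactants: 10 1-bromo-2,4-bis(methoxymethoxy)benzene; 8 (2S,3S)-5-bromo-N-methoxy-N-methyl-2-[4-(tosyloxy)phenyl]-2,3-dihydro-1-benzofuran-3-carboxamide
Product: 12 4-[(2S,3S)-3-[2,4-bis(methoxymethoxy)benzoyl]-5-bromo-2,3-dihydro-1-benzofuran-2-yl]phenyl 4-methylbenzenesulfonate (trans ketone), via 2,4-bis(methoxymethoxy)phenyllithium 11 (not isolated)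
Conditions: 10 (1.5 equiv), n-BuLi (1.4 equiv), THF, −78 °C; then 8, −78 → −40 °C; aq. NH4Cl
Reagents that add atoms: none
Why: Bromine–lithium exchange gives an aryllithium reactive enough to acylate at −78 °C, where the bromide and tosylate of 8 are left alone, and this Weinreb ketone synthesis should stop at the ketone because the chelated tetrahedral adduct survives until work-up, the configuration at C3 being of no consequence since the next step makes that carbon planar.

Step 7
Reactants: 12 4-[(2S,3S)-3-[2,4-bis(methoxymethoxy)benzoyl]-5-bromo-2,3-dihydro-1-benzofuran-2-yl]phenyl 4-methylbenzenesulfonate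
Product: 14 4-[(2R,3S)-3-[2,4-bis(methoxymethoxy)benzoyl]-5-bromo-3-hydroxy-2,3-dihydro-1-benzofuran-2-yl]phenyl 4-methylbenzenesulfonate (OH trans and aroyl cis to the C2 aryl group), via potassium enolate 13 (not isolated)
Conditions: KN(SiMe3)2, THF, −78 °C; then 2-(phenylsulfonyl)-3-phenyloxaziridine, −78 °C; aq. NH4Cl
Reagents that add atoms: 2-(phenylsulfonyl)-3-phenyloxaziridine, O=S(=O)(c1ccccc1)N1OC1c1ccccc1
Why: In this oxaziridine enolate hydroxylation (Davis oxidation) the planar exocyclic enolate at C3 should accept oxygen on the face opposite the C2 aryl group, so that the C3 stereocentre (S) is set by substrate control, and at −78 °C the enolate should not expel the ring oxygen because the C2–O1 bond lies close to the nodal plane of the enolate (the C2 descriptor changes from S to R only because C3 now outranks the aryl group).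

Step 8
Reactants: 10 1-bromo-2,4-bis(methoxymethoxy)benzene; 15 acrolein
Product: 17 1-[2,4-bis(methoxymethoxy)phenyl]prop-2-en-1-ol (racemic), via 2,4-bis(methoxymethoxy)phenylmagnesium bromide 16 (not isolated)
Conditions: 10, Mg turnings (cat. I2), THF, 40 °C; then acrolein, −78 → −40 °C; aq. NH4Cl
Reagents that add atoms: none
Why: Magnesium insertion into the electron-rich aryl bromide gives a chelate-stabilised Grignard reagent, chosen here because it is less basic than the lithium species and so adds 1,2 to acrolein (Grignard addition to an enal) with little anionic polymerisation of the enal, and the racemic carbinol centre is removed by the oxidation that follows.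

Step 9
Reactants: 17 1-[2,4-bis(methoxymethoxy)phenyl]prop-2-en-1-ol
Product: 18 1-[2,4-bis(methoxymethoxy)phenyl]prop-2-en-1-one
Conditions: MnO2, CH2Cl2, rt; used at once
Reagents that add atoms: none
Why: Manganese dioxide selectively oxidises a carbinol that is both benzylic and allylic, giving the aryl vinyl ketone under neutral conditions that do not trigger its polymerisation.

Step 10
Reactants: 14 4-[(2R,3S)-3-[2,4-bis(methoxymethoxy)benzoyl]-5-bromo-3-hydroxy-2,3-dihydro-1-benzofuran-2-yl]phenyl 4-methylbenzenesulfonate; 18 1-[2,4-bis(methoxymethoxy)phenyl]prop-2-en-1-one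
Product: 19 4-[(2R,3S)-3-[2,4-bis(methoxymethoxy)benzoyl]-5-[(1E)-3-[2,4-bis(methoxymethoxy)phenyl]-3-oxoprop-1-en-1-yl]-3-hydroxy-2,3-dihydro-1-benzofuran-2-yl]phenyl 4-methylbenzenesulfonate
Conditions: Pd2(dba)3 (cat.), [HP(t-Bu)3]BF4 (cat.), Cy2NMe, dioxane, 60 °C
Reagents that add atoms: none
Why: In this Mizoroki–Heck coupling zerovalent palladium inserts into the C5–Br bond, and syn carbopalladation of the vinyl ketone followed by syn β-hydride elimination should give the (E)-enone, the aryl tosylate, tertiary alcohol and MOM ethers being inert to this catalyst.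

Step 11
Reactants: 19 tosylate-protected Heck product
Product: 22 (2E)-1-[2,4-bis(methoxymethoxy)phenyl]-3-[(2S,3S)-3-[2,4-bis(methoxymethoxy)benzoyl]-3-hydroxy-2-(4-hydroxyphenyl)-2,3-dihydro-1-benzofuran-5-yl]prop-2-en-1-one, via kinetic C2-epimeric phenol 20 (not isolated), via ring-opened quinone methide 21 (not isolated)
Conditions: KOH (excess), dioxane/H2O (degassed, dilute), 60–70 °C; then dilute HCl to pH 6, 0 °C
Reagents that add atoms: none
Why: Hydroxide cleaves the aryl sulfonate at sulfur, and the freed phenoxide should reversibly open the C2–O1 bond to a para-quinone methide that recloses by 5-exo-trig attack of the benzo-ring phenoxide (the base-mediated C2 epimerisation known for 4'-hydroxyflavan-3-ols and phenolic phenylcoumarans), so that C2 equilibrates to the epimer expected to be more stable, with aryl trans to aroyl, while the quaternary C3 cannot change and the MOM ethers keep the resorcinol oxygens from capturing the quinone methide.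

Step 12
Reactants: 22 (2S,3S)-configured MOM-protected phenol
Product: 23 (2E)-1-(2,4-dihydroxyphenyl)-3-[(2S,3S)-3-(2,4-dihydroxybenzoyl)-3-hydroxy-2-(4-hydroxyphenyl)-2,3-dihydro-1-benzofuran-5-yl]prop-2-en-1-one (CNP0317806.1)
Conditions: 3 M aq. HCl, MeOH/THF, rt → 40 °C
Reagents that add atoms: none
Why: Acid-catalysed acetal exchange with methanol removes the four MOM ethers as dimethoxymethane, and conditions this mild should leave intact the C3 carbinol (its ionisation is disfavoured by the adjacent carbonyl group), the 2'-hydroxychalcone and the dihydrofuran ring.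

Compound list
1 | 4-hydroxyphenylboronic acid | OB(O)c1ccc(O)cc1 | starting material
2 | 4-(tosyloxy)phenylboronic acid | Cc1ccc(cc1)S(=O)(=O)Oc1ccc(cc1)B(O)O | intermediate
3 | 6-bromochromone (6-bromo-4H-chromen-4-one) | O=c1ccoc2ccc(Br)cc12 | starting material
4 | 4-[(2S)-6-bromo-4-oxo-3,4-dihydro-2H-chromen-2-yl]phenyl 4-methylbenzenesulfonate | O=C1C[C@@H](c2ccc(OS(=O)(=O)c3ccc(C)cc3)cc2)Oc2ccc(Br)cc21 | intermediate
5 | 4-[(2S)-6-bromo-4-methoxy-2H-chromen-2-yl]phenyl 4-methylbenzenesulfonate (enol ether, not isolated) | COC1=C[C@@H](c2ccc(OS(=O)(=O)c3ccc(C)cc3)cc2)Oc2ccc(Br)cc21 | intermediate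
6 | (2R,3R)-3-[acetoxy(phenyl)-λ3-iodanyl]-6-bromo-4,4-dimethoxy-2-[4-(tosyloxy)phenyl]chromane, iodine trans to the C2 aryl group (not isolated) | COC1(OC)[C@H](I(OC(C)=O)c2ccccc2)[C@@H](c2ccc(OS(=O)(=O)c3ccc(C)cc3)cc2)Oc2ccc(Br)cc21 | intermediate
7 | methyl (2S,3S)-5-bromo-2-[4-(tosyloxy)phenyl]-2,3-dihydro-1-benzofuran-3-carboxylate (trans) | Brc1ccc2c(c1)[C@H](C(=O)OC)[C@@H](c1ccc(OS(=O)(=O)c3ccc(C)cc3)cc1)O2 | intermediate
8 | (2S,3S)-5-bromo-N-methoxy-N-methyl-2-[4-(tosyloxy)phenyl]-2,3-dihydro-1-benzofuran-3-carboxamide | Brc1ccc2c(c1)[C@H](C(=O)N(C)OC)[C@@H](c1ccc(OS(=O)(=O)c3ccc(C)cc3)cc1)O2 | intermediate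
9 | 4-bromoresorcinol | Oc1ccc(Br)c(O)c1 | starting material
10 | 1-bromo-2,4-bis(methoxymethoxy)benzene | COCOc1ccc(Br)c(OCOC)c1 | intermediate
11 | 2,4-bis(methoxymethoxy)phenyllithium (not isolated) | [Li]c1ccc(OCOC)cc1OCOC | intermediate
12 | 4-[(2S,3S)-3-[2,4-bis(methoxymethoxy)benzoyl]-5-bromo-2,3-dihydro-1-benzofuran-2-yl]phenyl 4-methylbenzenesulfonate (trans) | Brc1ccc2c(c1)[C@H](C(=O)c1ccc(OCOC)cc1OCOC)[C@@H](c1ccc(OS(=O)(=O)c3ccc(C)cc3)cc1)O2 | intermediate
13 | potassium enolate of 12 (C3 planar, enolate geometry not defined, C2 unchanged; not isolated) | Brc1ccc2c(c1)C(=C([O-])c1ccc(OCOC)cc1OCOC)[C@@H](c1ccc(OS(=O)(=O)c3ccc(C)cc3)cc1)O2.[K+] | intermediate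
14 | 4-[(2R,3S)-3-[2,4-bis(methoxymethoxy)benzoyl]-5-bromo-3-hydroxy-2,3-dihydro-1-benzofuran-2-yl]phenyl 4-methylbenzenesulfonate | Brc1ccc2c(c1)[C@@](O)(C(=O)c1ccc(OCOC)cc1OCOC)[C@@H](c1ccc(OS(=O)(=O)c3ccc(C)cc3)cc1)O2 | intermediate
15 | acrolein | C=CC=O | starting material
16 | 2,4-bis(methoxymethoxy)phenylmagnesium bromide (not isolated) | Br[Mg]c1ccc(OCOC)cc1OCOC | intermediate
17 | 1-[2,4-bis(methoxymethoxy)phenyl]prop-2-en-1-ol (racemic) | C=CC(O)c1ccc(OCOC)cc1OCOC | intermediate
18 | 1-[2,4-bis(methoxymethoxy)phenyl]prop-2-en-1-one | C=CC(=O)c1ccc(OCOC)cc1OCOC | intermediate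
19 | 4-[(2R,3S)-3-[2,4-bis(methoxymethoxy)benzoyl]-5-[(1E)-3-[2,4-bis(methoxymethoxy)phenyl]-3-oxoprop-1-en-1-yl]-3-hydroxy-2,3-dihydro-1-benzofuran-2-yl]phenyl 4-methylbenzenesulfonate | O=C(/C=C/c1ccc2c(c1)[C@@](O)(C(=O)c1ccc(OCOC)cc1OCOC)[C@@H](c1ccc(OS(=O)(=O)c3ccc(C)cc3)cc1)O2)c1ccc(OCOC)cc1OCOC | intermediate
20 | (2E)-1-[2,4-bis(methoxymethoxy)phenyl]-3-[(2R,3S)-3-[2,4-bis(methoxymethoxy)benzoyl]-3-hydroxy-2-(4-hydroxyphenyl)-2,3-dihydro-1-benzofuran-5-yl]prop-2-en-1-one (kinetic C2 epimer, not isolated) | O=C(/C=C/c1ccc2c(c1)[C@@](O)(C(=O)c1ccc(OCOC)cc1OCOC)[C@@H](c1ccc(O)cc1)O2)c1ccc(OCOC)cc1OCOC | intermediate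
21 | ring-opened para-quinone methide: former C2 is the exocyclic methine of a 4-oxocyclohexa-2,5-dienylidene, the benzo ring carries a free OH, the carbinol carbon (former C3) is R (not isolated) | O=C(/C=C/c1ccc(O)c(c1)[C@@](O)(C(=O)c1ccc(OCOC)cc1OCOC)C=C1C=CC(=O)C=C1)c1ccc(OCOC)cc1OCOC | intermediate
22 | (2E)-1-[2,4-bis(methoxymethoxy)phenyl]-3-[(2S,3S)-3-[2,4-bis(methoxymethoxy)benzoyl]-3-hydroxy-2-(4-hydroxyphenyl)-2,3-dihydro-1-benzofuran-5-yl]prop-2-en-1-one | O=C(/C=C/c1ccc2c(c1)[C@@](O)(C(=O)c1ccc(OCOC)cc1OCOC)[C@H](c1ccc(O)cc1)O2)c1ccc(OCOC)cc1OCOC | intermediate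
23 | (2E)-1-(2,4-dihydroxyphenyl)-3-[(2S,3S)-3-(2,4-dihydroxybenzoyl)-3-hydroxy-2-(4-hydroxyphenyl)-2,3-dihydro-1-benzofuran-5-yl]prop-2-en-1-one | O=C(/C=C/c1ccc2c(c1)[C@@](O)(C(=O)c1ccc(O)cc1O)[C@H](c1ccc(O)cc1)O2)c1ccc(O)cc1O | target

Total step count: 12. Longest linear sequence: 9 steps (steps 1, 2, 3, 4, 6, 7, 10, 11, 12).

Steps most likely to fail, riskiest first

Step 11. The equilibration at C2 may settle at a poor epimer ratio, or the hot hydroxide treatment may be overtaken by base-driven degradation (retro-aldol cleavage of the enone, α-ketol rearrangement of the C3 carbinol). Fallback: the unveiling is moved ahead of the coupling, onto the simplest substrate, where epimers can be separated on silica and the unwanted one resubmitted. Setting out from 14, KOH in degassed dioxane/H2O at 60 °C would cleave the tosylate to the kinetic phenol, [2,4-bis(methoxymethoxy)phenyl][(2R,3S)-5-bromo-3-hydroxy-2-(4-hydroxyphenyl)-2,3-dihydro-1-benzofuran-3-yl]methanone F6, which in the same flask should equilibrate through its quinone methide to [2,4-bis(methoxymethoxy)phenyl][(2S,3S)-5-bromo-3-hydroxy-2-(4-hydroxyphenyl)-2,3-dihydro-1-benzofuran-3-yl]methanone F7. Heck coupling of F7 with 18 under the conditions of step 10, which tolerate a free phenol, would then give 22, where the main route resumes.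

Step 3. Dehydrogenation to the flavone, or migration of the C2 aryl group, may outrun the shift of the benzo carbon. Fallback: the same 1,2-shift is brought about as a Wolff ring contraction. Setting out from 4, kinetic deprotonation with LiN(SiMe3)2 in THF at −78 °C and C-acylation with 2,2,2-trifluoroethyl trifluoroacetate would give (2S)-6-bromo-2-[4-(tosyloxy)phenyl]-3-(trifluoroacetyl)chroman-4-one F1. Deacylative diazo transfer (MsN3, Et3N, H2O, MeCN) would give (2R)-6-bromo-3-diazo-2-[4-(tosyloxy)phenyl]chroman-4-one F2. Photolysis of F2 in MeOH would make the benzo carbon migrate to the carbene carbon and trap the ketene as a mixture of 7 and its C3 epimer, methyl (2S,3R)-5-bromo-2-[4-(tosyloxy)phenyl]-2,3-dihydro-1-benzofuran-3-carboxylate F3, which NaOMe in MeOH should equilibrate to the trans ester 7.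

Step 7. The potassium enolate may expel the ring oxygen (β-elimination with ring opening and loss of the C2 centre), or oxygen transfer may show poor facial selectivity. Fallback: a Rubottom oxidation through a neutral silyl enol ether made by soft enolisation, so that no free enolate is present. Setting out from 12, TBSOTf and Et3N in CH2Cl2 (−78 → 0 °C) would give 4-[(2R)-3-{[2,4-bis(methoxymethoxy)phenyl][(tert-butyldimethylsilyl)oxy]methylidene}-5-bromo-2,3-dihydro-1-benzofuran-2-yl]phenyl 4-methylbenzenesulfonate F4, in which C2 is spatially unchanged and only its descriptor differs from that of 12. Epoxidation with dimethyldioxirane in acetone/CH2Cl2 at −40 °C, anti to the C2 aryl group, followed by silyl migration, would give the silyloxy ketone 4-[(2R,3S)-3-[2,4-bis(methoxymethoxy)benzoyl]-5-bromo-3-[(tert-butyldimethylsilyl)oxy]-2,3-dihydro-1-benzofuran-2-yl]phenyl 4-methylbenzenesulfonate F5. HF·pyridine in THF at 0 °C would then release 14.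

Further compounds
F1 | step 3 | (2S)-6-bromo-2-[4-(tosyloxy)phenyl]-3-(trifluoroacetyl)chroman-4-one (C3 enolisable, not defined) | O=C1C(C(=O)C(F)(F)F)[C@@H](c2ccc(OS(=O)(=O)c3ccc(C)cc3)cc2)Oc2ccc(Br)cc21
F2 | step 3 | (2R)-6-bromo-3-diazo-2-[4-(tosyloxy)phenyl]chroman-4-one | O=C1C(=[N+]=[N-])[C@@H](c2ccc(OS(=O)(=O)c3ccc(C)cc3)cc2)Oc2ccc(Br)cc21
F3 | step 3 | methyl (2S,3R)-5-bromo-2-[4-(tosyloxy)phenyl]-2,3-dihydro-1-benzofuran-3-carboxylate (cis) | Brc1ccc2c(c1)[C@@H](C(=O)OC)[C@@H](c1ccc(OS(=O)(=O)c3ccc(C)cc3)cc1)O2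
F4 | step 7 | 4-[(2R)-3-{[2,4-bis(methoxymethoxy)phenyl][(tert-butyldimethylsilyl)oxy]methylidene}-5-bromo-2,3-dihydro-1-benzofuran-2-yl]phenyl 4-methylbenzenesulfonate (alkene geometry not defined) | Brc1ccc2c(c1)C(=C(O[Si](C)(C)C(C)(C)C)c1ccc(OCOC)cc1OCOC)[C@@H](c1ccc(OS(=O)(=O)c3ccc(C)cc3)cc1)O2
F5 | step 7 | 4-[(2R,3S)-3-[2,4-bis(methoxymethoxy)benzoyl]-5-bromo-3-[(tert-butyldimethylsilyl)oxy]-2,3-dihydro-1-benzofuran-2-yl]phenyl 4-methylbenzenesulfonate | Brc1ccc2c(c1)[C@@](O[Si](C)(C)C(C)(C)C)(C(=O)c1ccc(OCOC)cc1OCOC)[C@@H](c1ccc(OS(=O)(=O)c3ccc(C)cc3)cc1)O2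
F6 | step 11 | [2,4-bis(methoxymethoxy)phenyl][(2R,3S)-5-bromo-3-hydroxy-2-(4-hydroxyphenyl)-2,3-dihydro-1-benzofuran-3-yl]methanone | Brc1ccc2c(c1)[C@@](O)(C(=O)c1ccc(OCOC)cc1OCOC)[C@@H](c1ccc(O)cc1)O2
F7 | step 11 | [2,4-bis(methoxymethoxy)phenyl][(2S,3S)-5-bromo-3-hydroxy-2-(4-hydroxyphenyl)-2,3-dihydro-1-benzofuran-3-yl]methanone | Brc1ccc2c(c1)[C@@](O)(C(=O)c1ccc(OCOC)cc1OCOC)[C@H](c1ccc(O)cc1)O2
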